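1. Late in the grey run target falls more slowly than starting material falls early, and starting material reads 3% at 2.50 h, so a late reading is carried forward here by a single rate.

common to all: protic impurity 1.28 mM

| flask | starting material | remark | time |
|---|---|---|---|
| violet | 0.064 M | run made earlier |  |
| grey | 0.032 M | run made earlier |  |
| teal | 0.13 M | run made earlier |  |
| north | 0.064 M | a single well-mixed tank run continuously and read at steady state, 3.0 h in it on average |  |
| south | 0.064 M | a tube with plug flow, the mixed feed as stated, residence time 3.0 h | 3.0 h |
| south-east | 0.064 M | everything together in a closed stirred flask, run for 3.0 h | 3.0 h |
| south-west | 0.064 M (fed, over 2.40 h) | a stirred flask in which starting material is dosed at a steady rate over 2.40 h without added volume, worked up at 3.0 h | 3.0 h |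

violet run (percent of the starting material charged)

| time / min | target / % | starting material / % |
|---|---|---|
| 20.0 | 19 | 66 |
| 40.0 | 28 | 42 |
| 60.0 | 30 | 25 |
| 80.0 | 30 | 17 |
| 120 | 28 | 7 |

grey run (percent of the starting material charged)

| time / h | target / % | starting material / % |
|---|---|---|
| 0.333 | 24 | 69 |
| 0.833 | 38 | 36 |
| 1.50 | 41 | 16 |
| 2.50 | 33 | 3 |
| 4.00 | 22 | 2 |

teal run (percent of the starting material charged)

| time / h | target / % | starting material / % |
|---|---|---|
| 0.333 | 15 | 64 |
| 0.833 | 22 | 27 |
| 1.50 | 20 | 8 |
| 2.50 | 17 | 3 |
| 4.00 | 13 | 0 |

(readings scatter by 1.5 percentage points)

- the stated concentrations are those of everything mixed, before any reaction; amounts are the same in each set-up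
- the feed brings no volume worth counting
- the earlier runs were made in a closed, stirred flask

* the set-up with the highest amount of target at the outlet or at the end, in percent of the starting material put in ("none" if the first two lie within 2 percentage points) (north / south / south-east / south-west / none)
* amount of target at the outlet or at the end, in percent of the starting material put in, north
* amount of target at the outlet or at the end, in percent of the starting material put in, south
* amount of target at the outlet or at the end, in percent of the starting material put in, south-east
* amount of target at the outlet or at the end, in percent of the starting material put in, south-west

2. Let P be target in percent of charge and k_L the late decay constant, the apparent first-order constant in dP/dt = −k_L·P. Integration from an earlier time s gives P(t) = P(s)·exp(−k_L·(t−s)). The last two grey readings give k_L = 0.270 h⁻¹; they stand higher than the late teal readings, so scatter weighs less on them.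

3. Floor for south-east, and for south, a tube of equal residence time: violet has the same charge and reads 28% target and 7% starting material at 120 min. If that remainder makes no net target, P at 3.0 h is 21.4%.

4. Ceiling: if the remainder became target entirely, P is 26.7%.

5. Tightening: across the last violet interval, carried target and the reading give a surviving share s_P = 0.295 of starting material consumed. The ceiling, now an estimate and no longer a bound, drops to 22.9%, with the scatter of the readings on both ends.

6. The forecast names south-west: north 26%, south 23%, south-east 23%, south-west 34%, holding that “Plug flow and the closed flask are the same kinetically”. Its south-east value sits at the tightened ceiling.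

7. The simulation gives south-west as best: north 20.4%, south 22.8%, south-east 22.8%, south-west 28.8%. South-east lies inside the bracket.

    starting material + target → side product (k = 0.430 M⁻¹ min⁻¹)
    starting material → target (k = 0.0160 min⁻¹)
    starting material + protic impurity → quenched substrate (k = 2.40 M⁻¹ min⁻¹)
    target → over-reaction product (k = 0.00470 min⁻¹)

8. Neither south-east nor south-west has come to rest at 3.0 h. Carried by k_L to 30.0 h, ten times the time, south-east target becomes 0.0156%, against 0.0118% computed. South-west target becomes 0.0195%, against 0.0174%. Over that time, south-east side product moves from 51.8% to 52.6%, while its over-reaction product moves from 21.9% to 45.4%. South-west starting material falls from 12.6% to 0%, and its over-reaction product reaches 48.0%.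

(The numbers in the tables come from a simulation on assumed constants; noise was put on by code.)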